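The runs were computed on assumed constants; scatter was added.

5 questions stand on the board, and both people at it begin from one measure: how fast starting material disappears in a flask.

| flask | starting material | partner | second substrate | temperature | remark | time |
|---|---|---|---|---|---|---|
| grey | 0.16 M | 1.5 equiv | 2 equiv | −10 °C | run made earlier |  |
| ochre | 0.24 M | 1.5 equiv | 2 equiv | 10 °C | run made earlier |  |
| delta | 0.32 M | 1.50 equiv | 2.00 equiv | 10 °C |  | 2.5 h |
| zeta | 0.32 M | 1.50 equiv | 2.00 equiv | −5 °C |  | 2.5 h |
| alpha | 0.32 M | 1.50 equiv | 2.00 equiv | 25 °C |  | 2.5 h |
| theta | 0.32 M | 1.50 equiv | 2.00 equiv |  | at −5 °C until 50 min, from then on at 25 °C | 2.5 h |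

grey run (percent of the starting material charged)

| time / h | target / % | starting material / % |
|---|---|---|
| 0.417 | 5.4 | 91.6 |
| 0.833 | 8.4 | 83.1 |
| 1.33 | 12.0 | 75.0 |
| 2.50 | 20.4 | 60.9 |
| 5.00 | 26.2 | 40.0 |

ochre run (percent of the starting material charged)

| time / min | target / % | starting material / % |
|---|---|---|
| 25.0 | 20.1 | 42.7 |
| 50.0 | 19.4 | 25.5 |
| 80.0 | 16.0 | 15.8 |
| 90.0 | 14.0 | 14.2 |
| 120 | 10.5 | 10.8 |

(scatter of a reading: 1 percentage point)

- the numbers in the tables scatter by 1 percentage point (one standard deviation)
- on the list of suspects stand: starting material + partner <-> target; second substrate + partner -> second product; starting material + second substrate -> cross product; target <-> isomer of the product; target -> over-reaction product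

- the flask with the highest amount of target, in percent of the starting material charged ("all alike" if they lie within 1.5 percentage points) (delta / zeta / alpha / theta / all alike)
- final target, as a percentage of the starting material charged, in delta
- final target, as a percentage of the starting material charged, in zeta
- final target, as a percentage of the starting material charged, in alpha
- final target, as a percentage of the starting material charged, in theta

Call the clock rate of a run ln(charged/left)/time at its earliest reading, the constant of a pseudo-first-order fall of starting material. With the equivalents held, [partner] and [second substrate] scale with [starting material] at the start, so for bimolecular steps the clock rate scales with that one concentration.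

The grey run gives 0.210 h⁻¹ at 0.16 M, and the ochre run gives 2.04 h⁻¹ at 0.24 M. Per unit of concentration, the ochre run is faster by a factor of 6.47, a reading that carries the scatter. I take the logarithm of the rate as linear in temperature across this span. At −5 °C and 0.32 M, this gives a cold clock rate of 0.671 h⁻¹. Delta, at the ochre temperature, gets 2.72 h⁻¹. So delta starts on a clock 4.05 times that of zeta, faster. These are rates of the early stretch: kept up to 120 min, the clock of the ochre run would leave 1.69% of the starting material, and that run reads 10.8%.

The first person holds that target is a fixed share of what has been converted. The grey run reads 0.522 at 2.50 h, so this person, carrying the early clocks to the end, puts delta near 52.1% and zeta near 42.4%, and expects the faster clock to win.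

The second holds that target is a transit species. In the ochre run it falls from 16.0% to 10.5% between 80.0 min and 120 min, a tail of 0.632 h⁻¹. That tail is slower than the clock of delta, so in delta the fall of target should outlast the conversion. The forecast is this side's number: zeta the best, with 30% there, 8% in delta, 1.5% in alpha and 2% in theta. Its ground for the warm flasks is that “target loss seems at least as temperature-sensitive”.

The flasks give zeta as the best: 32.1% in zeta, 7.76% in delta, 0.0744% in alpha and 0.337% in theta.

    starting material + partner ⇌ target (K = 1.20 M⁻¹, k = 0.00300 M⁻¹ s⁻¹, Ea = 57.0 kJ mol⁻¹, ΔH = −37.0 kJ mol⁻¹)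
    second substrate + partner → second product (k = 1.70 × 10⁻⁴ M⁻¹ s⁻¹, Ea = 82.0 kJ mol⁻¹)
    starting material + second substrate → cross product (k = 0.00390 M⁻¹ s⁻¹, Ea = 70.0 kJ mol⁻¹)
    target ⇌ isomer of the product (K = 0.420, k = 4.50 × 10⁻⁴ s⁻¹, Ea = 90.0 kJ mol⁻¹, ΔH = −17.0 kJ mol⁻¹)
    target → over-reaction product (k = 3.00 × 10⁻⁴ s⁻¹, Ea = 93.0 kJ mol⁻¹)
    (constants at 25 °C)

The share view keeps the cold, early stretch: at the change of temperature, theta held 21.1% target with 44.0% of the starting material gone, a share of 0.480. The cold clock rate of 0.671 h⁻¹ puts starting material in zeta at 43.2% after 1.25 h, where that flask holds 43.7%, and in theta at 57.2% after 0.833 h, where that flask holds 56.0%.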